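Late in the autumn run, Z read 0% at 8.00 min, yet E went on from 19.4% to 37.6% by 12.0 min. So E grew from something Z had already become. Z also fell faster in the winter run, with more L: 42.9% against 52.9% at 1.00 min. I therefore treated L as a reagent and wrote its balance.

| flask | Z | L | remark | time |
|---|---|---|---|---|
| autumn | 0.0020 M | 0.021 M | run made earlier |  |
| winter | 0.0020 M | 0.028 M | run made earlier |  |
| Sunday's | 0.0020 M | 0.0140 M |  | 1.0 h |
| Thursday's | 0.0060 M | 0.0140 M |  | 1.0 h |
| Saturday's | 0.020 M | 0.0140 M |  | 1.0 h |

| run | time / min | E / % | Z / % |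
|---|---|---|---|
| autumn | 1.00 | 0.9 | 52.9 |
| autumn | 3.00 | 2.2 | 17.0 |
| autumn | 6.00 | 10.8 | 3.7 |
| autumn | 8.00 | 19.4 | 0 |
| autumn | 12.0 | 37.6 | 0 |
| winter | 1.00 | 0 | 42.9 |
| winter | 3.00 | 3.0 | 6.0 |
| winter | 6.00 | 13.7 | 0.6 |
| winter | 8.00 | 22.6 | 0 |
| winter | 12.0 | 39.8 | 0 |

(scatter of a reading: 1 percentage point)

- [E] at the end for Sunday's, Thursday's, Saturday's, in this order
- the course of these numbers from the first flask to the last (rises all the way / rises, then falls / falls, then rises / falls all the way / hardly changes)

- "hardly changes" means that all values lie within two and a half points (for a concentration: within two and a half percent of the largest)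

I set two amounts against each other, the L charged and the Z charged. Saturday's ratio of L charged to Z charged, r = 0.700, compared with 7.00 on Sunday's and 2.33 on Thursday's. I took each Z to need at least one L, but the readings did not show whether a later step took another. Thursday's r lay above two and Saturday's below one. So, either way, I held L sufficient on Thursday's and made it the limiting reagent on Saturday's. I committed to Thursday's E standing a factor 3.00 above Sunday's, and to Saturday's E staying below 0.0140 M.

The forecast gave 0.002 M, 0.0048 M and 2.000 × 10⁻⁴ M, rises, then falls, noting “Saturday is the least certain”.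

The flasks gave 0.00159 M, 0.00467 M and 0.00314 M, rises, then falls; Thursday's stood 2.94 times Sunday's.

    Z + L → D (k = 0.520 M⁻¹ s⁻¹)
    L + D → J (k = 0.710 M⁻¹ s⁻¹)
    J → X (k = 2.80 × 10⁻⁴ s⁻¹)
    X → Q (k = 9.20 × 10⁻⁴ s⁻¹)
    J ⇌ G (K = 16.0, k = 0.00120 s⁻¹)
    X → E (k = 0.0180 s⁻¹)
    G → Q (k = 0.00210 s⁻¹)
    G → X (k = 0.00890 s⁻¹)

Sunday's flask used 2.00 L per Z charged, matching the two L-taking steps. Sunday's E of 0.00159 M fell to 3.66 × 10⁻⁴ M with the passing of G into X taken out, so that step carries a part of it. Saturday's r of 0.700 stood below that: L ended at 0% of its charge, Z at 49.7%, and 30.7% of the Z waited as D, which needs a second L. With the wearing away of L taken out, Saturday's E came to 0.0159 M against 0.00314 M, so that wearing away is a part of the shortfall, a factor of 5.08.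

The earlier runs and the new flask were generated by integration for substances that don't exist; scatter was added.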